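The pitfall in this flask is to extend Friday's nearly straight fall of J as a line out to the asked time, because that run stops with J still at 85.0%.

| setting | Friday's | flask |
|---|---|---|
| J | 0.14 M | 0.14 M |
| Ek | 1.05 equiv | 1.05 equiv |
| remark | the very flask that is asked about, followed so far |  |
| time |  | 20 min |

Friday's run (percent of the J charged)

| time / min | X / % | J / % |
|---|---|---|
| 1.00 | 1.3 | 97.6 |
| 2.00 | 2.5 | 94.6 |
| 3.00 | 4.7 | 91.7 |
| 4.00 | 6.4 | 90.2 |
| 5.00 | 9.0 | 88.1 |
| 6.00 | 11.1 | 85.0 |

(each reading ± 0.5 percentage points)

* how much X there is at 20 min, in percent of the J charged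
* concentration of E in solution at 20 min, in percent of saturation

1. Take J as the concentration that sets the order, and take that order as first. This is a choice, since readings this short cannot part a decay from a line. Friday's last J reading, scaled from 6.00 min to 20 min, gives 0.542: the decay number, the count of e-foldings of J that fit into the asked time. The fraction of J left is exp(−N), or 58.2%.

2. Test it on J. At 3.00 min the number gives 92.2% against a reading of 91.7%, about one scatter of 0.5 percentage points apart.

3. For X, one number is not enough. J and X together fall short of the charge by 3.60% at 3.00 min and 3.90% at 6.00 min, a gap that stays flat. I therefore read J's loss as the rate-limiting step and reckon X as the fraction lost minus that gap: 37.9%.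

4. E was never read, so I put no number of my own on it.

5. The forecast says 36% of X and 80% of saturation, with E “held somewhat below it if the reaction consumes E while solid remains”.

6. The flask gives 36.3% of X and 58.3% of J. E stands at 99.8% of saturation.

    G → Qa (k = 0.100 min⁻¹)
    Z ⇌ G (K = 0.130, k = 0.0350 min⁻¹)
    Q ⇌ Z (K = 30.0, k = 0.0850 min⁻¹)
    Z → D (k = 1.10 min⁻¹)
    J → Q (k = 0.0270 min⁻¹)
    Q → X (k = 0.840 min⁻¹)
    Ek ⇌ E, rate k7*(cs7 - [E]) while solid is left; crystals form when [E] > cs7 (solubility = 0.130 M, k = 0.320 min⁻¹)

Left until 50 min, the same flask has a decay number of 1.35. That reckons 25.9% of J and, with the same gap, 70.3% of X. The flask holds 25.9% of J and 66.6% of X, so X stands lower than reckoned by 3.7 points. Beside them stand 0.780% of Q and 6.60% of D.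

Readings and results are calculated on assumed constants, and the scatter is random.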